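The route rests on tracing the C4/C4'' carbonyl oxygens and the C3/C3'' hydrogens back to a 3,3''-bi(2H-chromene). In each pyran ring C the C3=C4 bond lies next to the aryl-bearing C2 stereocentre. The C2 and C2'' aryl groups can therefore decide the face on which borane adds. One double hydroboration–oxidation places H on C3/C3'' and OH on C4/C4'', creating four stereocentres and both 2,3-cis relationships. The precursor is the (2R,2''R)-bichromene that already carries the 7''-methoxy group beside three benzyl ethers, so no late selective methylation is needed. It comes from an (R,R)-ynediol by two successive SNAr arylations, methylenation and dienyne ring-closing metathesis.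

Key step: step 11

Remark: flavanone numbering is used, with double primes for the 7-methoxy half; the target reads as (2S,3S,2''S,3''S), 2,3-cis in both halves (C2/C2'' are R in 7 and 14–17 and S in 19–21 through a change of CIP priorities only, not of shape), and it is assumed to hold this configuration under neutral conditions, so no base or strong acid is used after step 11.

Step 1
Reactants: 1 acetylene; 2 4-methoxybenzaldehyde (2 equiv)
Product: 4 1,4-bis(4-methoxyphenyl)but-2-yne-1,4-diol (dl/meso mixture), via ethynediylbis(magnesium bromide) 3 (not isolated)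
Conditions: EtMgBr (2 equiv), THF, 0 → 45 °C; then 2, 0 °C → rt; H2O
Reagents that add atoms: none
Why: Double Grignard 1,2-addition of the bis(bromomagnesium) derivative of acetylene to two aldehyde molecules builds the whole four-carbon chain at once; the carbinol centres form unselectively, which is harmless because step 2 erases them.

Step 2
Reactants: 4 1,4-bis(4-methoxyphenyl)but-2-yne-1,4-diol
Product: 5 1,4-bis(4-methoxyphenyl)but-2-yne-1,4-dione
Conditions: MnO2 (activated, excess), CH2Cl2, rt
Reagents that add atoms: none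
Why: MnO2 oxidation is selective for alcohols that are both benzylic and propargylic and runs under neutral conditions that spare the electrophilic ynedione.

Step 3
Reactants: 5 1,4-bis(4-methoxyphenyl)but-2-yne-1,4-dione
Product: 7 (1R,4R)-1,4-bis(4-methoxyphenyl)but-2-yne-1,4-diol, via bis(9-BBN borinate) 6 (not isolated)
Conditions: (R)-Alpine-Borane (B-isopinocampheyl-9-BBN from (+)-α-pinene, 4 equiv), THF (concentrated), rt; then HOCH2CH2NH2, Et2O, 0 °C; meso-diol removed by chromatography
Reagents that add atoms: none
Why: Midland reduction, in which hydride passes from the pinanyl C–H to the carbonyl through a six-membered boat-like transition state with the slim linear alkynyl group next to the pinane methyl and the aryl group pointing away, so the choice between the two flanking π-groups is purely steric, the reagent from (+)-α-pinene should set both carbinol centres as R, and a wrong event at either carbonyl ends mainly in the separable meso-diol, which raises the enantiopurity of the C2-symmetric diol.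

Step 4
Reactants: 8 2,6-difluoro-4-methoxybenzaldehyde; 9 benzyl alcohol
Product: 10 2-(benzyloxy)-6-fluoro-4-methoxybenzaldehyde
Conditions: NaH (1.0 equiv), 9 (1.0 equiv), THF, 0 °C → rt
Reagents that add atoms: none
Why: SNAr (addition–elimination) at one of two equivalent C–F bonds ortho to the formyl group, so no regioisomer is possible, and the alkoxy group that enters weakens the acceptor so that the second fluoride stays.

Step 5
Reactants: 11 2,6-difluoro-4-hydroxybenzaldehyde
Product: 12 4-(benzyloxy)-2,6-difluorobenzaldehyde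
Conditions: BnBr, K2CO3, DMF, rt
Reagents that add atoms: benzyl bromide, BrCc1ccccc1
Why: Williamson etherification of an acidic phenol para to a formyl group with carbonate base, too mild to touch the C–F bonds.

Step 6
Reactants: 12 4-(benzyloxy)-2,6-difluorobenzaldehyde; 9 benzyl alcohol
Product: 13 2,4-bis(benzyloxy)-6-fluorobenzaldehyde
Conditions: NaH (1.0 equiv), 9 (1.0 equiv), THF, 0 °C → rt
Reagents that add atoms: none
Why: The same SNAr monosubstitution as in step 4, again on two equivalent ortho fluorides, so the substitution pattern is unambiguous.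

Step 7
Reactants: 7 (1R,4R)-1,4-bis(4-methoxyphenyl)but-2-yne-1,4-diol (2.5 equiv, excess recovered); 10 2-(benzyloxy)-6-fluoro-4-methoxybenzaldehyde
Product: 14 2-(benzyloxy)-6-{[(1R,4R)-4-hydroxy-1,4-bis(4-methoxyphenyl)but-2-yn-1-yl]oxy}-4-methoxybenzaldehyde
Conditions: NaH (1.0 equiv relative to 10), DMF, 0 °C; then 10, 0 °C → rt
Reagents that add atoms: none
Why: SNAr of the sodium carbinolate at the C–F bond ortho to the formyl group (both alkoxy groups are meta to the attacked carbon and do not destabilise the Meisenheimer adduct); the carbinol C–O bond is never broken, so R is retained, the two hydroxyls are homotopic, so only one mono-ether can form, and the recoverable excess of 7 holds back double arylation.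

Step 8
Reactants: 14 mono-ether aldehyde; 13 2,4-bis(benzyloxy)-6-fluorobenzaldehyde
Product: 15 2,4-bis(benzyloxy)-6-{[(1R,4R)-4-[3-(benzyloxy)-2-formyl-5-methoxyphenoxy]-1,4-bis(4-methoxyphenyl)but-2-yn-1-yl]oxy}benzaldehyde
Conditions: NaH (1.05 equiv), DMF, 0 °C; then 13 (1.2 equiv), 0 °C → rt
Reagents that add atoms: none
Why: A second SNAr of the same type on the remaining carbinolate, again with retention because only the O–H bond reacts, which fixes the unsymmetrical pattern of rings A and A'' early and without ambiguity.

Step 9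
Reactants: 15 bis-ether dialdehyde
Product: 16 (1R,4R)-1-[3,5-bis(benzyloxy)-2-vinylphenoxy]-4-[3-(benzyloxy)-5-methoxy-2-vinylphenoxy]-1,4-bis(4-methoxyphenyl)but-2-yne
Conditions: MePPh3Br (3 equiv), KOtBu (2.8 equiv), THF, 0 °C; then 15, 0 °C → rt
Reagents that add atoms: methyltriphenylphosphonium bromide, C[P+](c1ccccc1)(c1ccccc1)c1ccccc1.[Br-]
Why: Double Wittig methylenation, in which the non-stabilised ylide adds to the aldehydes much faster than it could deprotonate the propargylic C–H, so the two stereocentres are untouched.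

Step 10
Reactants: 16 dienyne
Product: 17 (2R,2''R)-5,5'',7-tris(benzyloxy)-7''-methoxy-2,2''-bis(4-methoxyphenyl)-2H,2''H-3,3''-bichromene
Conditions: second-generation Grubbs catalyst RuCl2(=CHPh)(PCy3)(SIMes) (10 mol %), CH2Cl2 (dilute), 40 °C, dark
Reagents that add atoms: none
Why: Tandem dienyne ring-closing metathesis, in which the ruthenium benzylidene formed at either styrene adds to the alkyne in the exo mode to close the first pyran ring and the resulting vinylcarbene closes the second on the other styrene with loss of ethylene, as known for 2-vinylaryl propargyl ethers and for dienynes with a central alkyne; C2 and C2'' are spectators, and the low temperature and darkness guard against electrocyclic opening of the 2H-chromenes, which would racemise them.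

Step 11
Reactants: 17 (2R,2''R)-bichromene
Product: 19 (2S,3R,4R,2''S,3''R,4''R)-5,7,5''-tris(benzyloxy)-7''-methoxy-2,2''-bis(4-methoxyphenyl)-3,3''-bichromane-4,4''-diol (2,3-cis/3,4-trans in each half), via 4,4''-bis(boranyl) adduct 18 (not isolated)
Conditions: BH3·THF (6 equiv), THF, 0 °C → rt (17 added slowly to the borane); then 3 M NaOH, 30% H2O2, 0 °C; neutral work-up
Reagents that add atoms: hydrogen peroxide, OO
Why: Hydroboration–oxidation of the kind known for flav-3-enes and 1-arylcycloalkenes, in which each trisubstituted C3=C4 bond takes up H–B in a concerted four-centre syn addition, boron bonding to the CH terminus C4 (C4'') and hydrogen to the fully substituted C3 (C3''); no ring is closed. A(1,2) strain with the bulky chromenyl group on C3 pushes each C2 aryl group into the pseudo-axial position, where it covers one face of its own ring C, so borane comes from the other face: C2 thus controls C3 and C4, C2'' controls C3'' and C4'', and the C3–C3'' bond ends cis to both aryl groups. Alkaline peroxide then exchanges boron for hydroxyl by a 1,2-shift from boron to oxygen with retention, which gives the 3,4-trans alcohols. The step needs regioselectivity (boron at C4, secured by the substitution pattern of the alkene, which should outweigh the donor effect of ring A) and facial selectivity (secured by the two homochiral C2 centres, which make both additions matched). If the first C4–BH2 group adds intramolecularly to the second alkene, the borolane formed anti to the C2'' aryl group is the all-trans one and leads to the same diol, so the inverse addition to excess borane is a precaution and not a requirement.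

Step 12
Reactants: 19 bis(flavan-4-ol)
Product: 20 (2S,3S,2''S,3''S)-5,7,5''-tris(benzyloxy)-7''-methoxy-2,2''-bis(4-methoxyphenyl)-3,3''-bichromane-4,4''-dione
Conditions: Dess–Martin periodinane (3 equiv), pyridine, CH2Cl2, 0 °C → rt
Reagents that add atoms: none
Why: Dess–Martin oxidation converts both benzylic alcohols to ketones under buffered, nearly neutral conditions, so the acid-labile flavan-4-ols do not ionise and the epimerisable cis centres C3 and C3'' are kept.

Step 13
Reactants: 20 tri-O-benzyl biflavanone
Product: 21 (2S,3S,2''S,3''S)-5,7,5''-trihydroxy-7''-methoxy-2,2''-bis(4-methoxyphenyl)-3,3''-bichromane-4,4''-dione (target)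
Conditions: H2 (1 atm), 10% Pd/C, EtOAc–MeOH, rt
Reagents that add atoms: none
Why: Catalytic hydrogenolysis of the three aryl benzyl ethers under neutral conditions, a standard final step for flavanones in which the cyclic C2–O1 bond, the aryl ketones and the C3 configuration survive.

Compound list
1 | acetylene | C#C | starting material
2 | 4-methoxybenzaldehyde | COc1ccc(C=O)cc1 | starting material
3 | ethynediylbis(magnesium bromide) | Br[Mg]C#C[Mg]Br | intermediate
4 | 1,4-bis(4-methoxyphenyl)but-2-yne-1,4-diol (dl/meso mixture) | COc1ccc(C(O)C#CC(O)c2ccc(OC)cc2)cc1 | intermediate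
5 | 1,4-bis(4-methoxyphenyl)but-2-yne-1,4-dione | COc1ccc(C(=O)C#CC(=O)c2ccc(OC)cc2)cc1 | intermediate
6 | (1R,4R)-1,4-bis(9-borabicyclo[3.3.1]nonan-9-yloxy)-1,4-bis(4-methoxyphenyl)but-2-yne | COc1ccc([C@@H](OB2C3CCCC2CCC3)C#C[C@H](OB2C3CCCC2CCC3)c2ccc(OC)cc2)cc1 | intermediate
7 | (1R,4R)-1,4-bis(4-methoxyphenyl)but-2-yne-1,4-diol | COc1ccc([C@@H](O)C#C[C@H](O)c2ccc(OC)cc2)cc1 | intermediate
8 | 2,6-difluoro-4-methoxybenzaldehyde | COc1cc(F)c(C=O)c(F)c1 | starting material
9 | benzyl alcohol | OCc1ccccc1 | starting material
10 | 2-(benzyloxy)-6-fluoro-4-methoxybenzaldehyde | COc1cc(F)c(C=O)c(OCc2ccccc2)c1 | intermediate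
11 | 2,6-difluoro-4-hydroxybenzaldehyde | O=Cc1c(F)cc(O)cc1F | starting material
12 | 4-(benzyloxy)-2,6-difluorobenzaldehyde | O=Cc1c(F)cc(OCc2ccccc2)cc1F | intermediate
13 | 2,4-bis(benzyloxy)-6-fluorobenzaldehyde | O=Cc1c(F)cc(OCc2ccccc2)cc1OCc1ccccc1 | intermediate
14 | 2-(benzyloxy)-6-{[(1R,4R)-4-hydroxy-1,4-bis(4-methoxyphenyl)but-2-yn-1-yl]oxy}-4-methoxybenzaldehyde | COc1ccc([C@@H](O)C#C[C@H](Oc2cc(OC)cc(OCc3ccccc3)c2C=O)c2ccc(OC)cc2)cc1 | intermediate
15 | 2,4-bis(benzyloxy)-6-{[(1R,4R)-4-[3-(benzyloxy)-2-formyl-5-methoxyphenoxy]-1,4-bis(4-methoxyphenyl)but-2-yn-1-yl]oxy}benzaldehyde | COc1ccc([C@@H](Oc2cc(OCc3ccccc3)cc(OCc3ccccc3)c2C=O)C#C[C@H](Oc2cc(OC)cc(OCc3ccccc3)c2C=O)c2ccc(OC)cc2)cc1 | intermediate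
16 | (1R,4R)-1-[3,5-bis(benzyloxy)-2-vinylphenoxy]-4-[3-(benzyloxy)-5-methoxy-2-vinylphenoxy]-1,4-bis(4-methoxyphenyl)but-2-yne | COc1ccc([C@@H](Oc2cc(OCc3ccccc3)cc(OCc3ccccc3)c2C=C)C#C[C@H](Oc2cc(OC)cc(OCc3ccccc3)c2C=C)c2ccc(OC)cc2)cc1 | intermediate
17 | (2R,2''R)-5,5'',7-tris(benzyloxy)-7''-methoxy-2,2''-bis(4-methoxyphenyl)-2H,2''H-3,3''-bichromene | COc1ccc([C@H]2Oc3cc(OCc4ccccc4)cc(OCc4ccccc4)c3C=C2C2=Cc3c(OCc4ccccc4)cc(OC)cc3O[C@@H]2c2ccc(OC)cc2)cc1 | intermediate
18 | 4,4''-bis(boranyl) adduct of 17 (BH2 on C4 and C4'', cis to H-3 and H-3'', anti to the C2 and C2'' aryl groups) | COc1ccc([C@H]2Oc3cc(OCc4ccccc4)cc(OCc4ccccc4)c3[C@H](B)[C@H]2[C@@H]2[C@@H](B)c3c(OCc4ccccc4)cc(OC)cc3O[C@@H]2c2ccc(OC)cc2)cc1 | intermediate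
19 | (2S,3R,4R,2''S,3''R,4''R)-5,7,5''-tris(benzyloxy)-7''-methoxy-2,2''-bis(4-methoxyphenyl)-3,3''-bichromane-4,4''-diol | COc1ccc([C@H]2Oc3cc(OCc4ccccc4)cc(OCc4ccccc4)c3[C@H](O)[C@H]2[C@@H]2[C@@H](O)c3c(OCc4ccccc4)cc(OC)cc3O[C@@H]2c2ccc(OC)cc2)cc1 | intermediate
20 | (2S,3S,2''S,3''S)-5,7,5''-tris(benzyloxy)-7''-methoxy-2,2''-bis(4-methoxyphenyl)-3,3''-bichromane-4,4''-dione | COc1ccc([C@H]2Oc3cc(OCc4ccccc4)cc(OCc4ccccc4)c3C(=O)[C@H]2[C@@H]2C(=O)c3c(OCc4ccccc4)cc(OC)cc3O[C@@H]2c2ccc(OC)cc2)cc1 | intermediate
21 | (2S,3S,2''S,3''S)-5,7,5''-trihydroxy-7''-methoxy-2,2''-bis(4-methoxyphenyl)-3,3''-bichromane-4,4''-dione | COc1ccc([C@H]2Oc3cc(O)cc(O)c3C(=O)[C@H]2[C@@H]2C(=O)c3c(O)cc(OC)cc3O[C@@H]2c2ccc(OC)cc2)cc1 | target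

Total step count: 13. Longest linear sequence: 10 steps (1, 2, 3, 7, 8, 9, 10, 11, 12, 13).

Steps most likely to fail

Step 11. The donor-rich ring A polarises C3=C4 against the steric preference. Part of the boron may therefore end on C3, from where β-elimination of O1 would open ring C. The crowded second addition may also stall or lose facial control. The fallback sets out from 17 and brings in hydrogen and oxygen separately.
- Both C3=C4 bonds are hydrogenated with [Ir(cod)(PCy3)(py)]PF6 and H2 in CH2Cl2, a catalyst that leaves benzyl ethers alone. Syn delivery of H2 to the face away from each pseudo-axial aryl group should give the 2,3-cis biflavan (2S,3S,2''S,3''S)-5,7,5''-tris(benzyloxy)-7''-methoxy-2,2''-bis(4-methoxyphenyl)-3,3''-bichromane F1.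
- DDQ in wet CH2Cl2 then abstracts hydride from C4 and C4'', the positions activated by the dialkoxy rings A. This is the reaction type used to functionalise C4 of O-benzylated flavan-3-ols.
- Water traps the cations to give 5,7,5''-tris(benzyloxy)-7''-methoxy-2,2''-bis(4-methoxyphenyl)-3,3''-bichromane-4,4''-diol of undefined C4/C4'' configuration F2.
- The conditions of step 12 convert F2 into 20, where the route is rejoined.

Step 10. The catalyst may rest as a chelated 2-alkoxybenzylidene. The fully substituted vinylcarbene formed after the first closure may decay or oligomerise before it reaches the second, doubly ortho-substituted styrene. Forcing turnover by heat would invite electrocyclic racemisation. The fallback sets out from 16 and splits the cascade into one intermolecular and two ordinary intramolecular events, none of which needs a disubstituted carbene.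
- Cross enyne metathesis with ethylene (1 atm, RuCl2(=CHPh)(PCy3)(SIMes), CH2Cl2, rt) lets the small methylidene attack the alkyne. This should give the tetraene (R,R)-2,3-bis[aryloxy(4-methoxyphenyl)methyl]buta-1,3-diene that carries the two vinylaryl ethers of 16 F3, which is isolated.
- With ethylene purged, the second-generation Hoveyda–Grubbs catalyst RuCl2(=CH-C6H4-2-OiPr)(SIMes) (CH2Cl2, 40 °C, dark) closes each styrene onto its neighbouring 1,1-disubstituted methylene, and the route is rejoined at 17.

Step 7. Displacement at the hindered, donor-substituted fluoroarene may be slower than hydride transfer from the carbinolate to the formyl group, or slower than base-induced propargyl-to-allenyl isomerisation of the product. Double arylation would also consume the mono-ether. The fallback sets out from 7 and replaces the formyl activator by a nitrile. The nitrile is slimmer, activates SNAr at least as well and cannot take up hydride or alkoxide from the carbinolate, so a lower temperature suffices.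
- Purchased 2,6-difluoro-4-methoxybenzonitrile F4 and 9 (NaH, THF, 0 °C) give 2-(benzyloxy)-6-fluoro-4-methoxybenzonitrile F5.
- SNAr with the sodium salt of excess 7 (DMF, 0 °C) gives 2-(benzyloxy)-6-{[(1R,4R)-4-hydroxy-1,4-bis(4-methoxyphenyl)but-2-yn-1-yl]oxy}-4-methoxybenzonitrile F6.
- iBu2AlH (toluene, −78 °C) followed by mild hydrolysis of the imine returns the route at 14.

Further compounds
F1 | step 11 | (2S,3S,2''S,3''S)-5,7,5''-tris(benzyloxy)-7''-methoxy-2,2''-bis(4-methoxyphenyl)-3,3''-bichromane | COc1ccc([C@H]2Oc3cc(OCc4ccccc4)cc(OCc4ccccc4)c3C[C@H]2[C@@H]2Cc3c(OCc4ccccc4)cc(OC)cc3O[C@@H]2c2ccc(OC)cc2)cc1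
F2 | step 11 | (2S,2''S; 2,3-cis in both halves)-5,7,5''-tris(benzyloxy)-7''-methoxy-2,2''-bis(4-methoxyphenyl)-3,3''-bichromane-4,4''-diol, C4 and C4'' undefined | COc1ccc([C@H]2Oc3cc(OCc4ccccc4)cc(OCc4ccccc4)c3C(O)[C@H]2[C@@H]2C(O)c3c(OCc4ccccc4)cc(OC)cc3O[C@@H]2c2ccc(OC)cc2)cc1
F3 | step 10 | (R,R)-2-{[3,5-bis(benzyloxy)-2-vinylphenoxy](4-methoxyphenyl)methyl}-3-{[3-(benzyloxy)-5-methoxy-2-vinylphenoxy](4-methoxyphenyl)methyl}buta-1,3-diene | COc1ccc([C@@H](Oc2cc(OCc3ccccc3)cc(OCc3ccccc3)c2C=C)C(=C)C(=C)[C@H](Oc2cc(OC)cc(OCc3ccccc3)c2C=C)c2ccc(OC)cc2)cc1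
F4 | step 7 | 2,6-difluoro-4-methoxybenzonitrile (purchased) | COc1cc(F)c(C#N)c(F)c1
F5 | step 7 | 2-(benzyloxy)-6-fluoro-4-methoxybenzonitrile | COc1cc(F)c(C#N)c(OCc2ccccc2)c1
F6 | step 7 | 2-(benzyloxy)-6-{[(1R,4R)-4-hydroxy-1,4-bis(4-methoxyphenyl)but-2-yn-1-yl]oxy}-4-methoxybenzonitrile | COc1ccc([C@@H](O)C#C[C@H](Oc2cc(OC)cc(OCc3ccccc3)c2C#N)c2ccc(OC)cc2)cc1
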